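**Plan**

1. Retrosynthesis: the tetralone is cut at C1–C2 and C3–C4, so C2–C3 leaves as an acrylate and the remainder is a hydroxy-o-quinodimethane whose termini are the carbonyl carbon C1 and the diarylmethine carbon C4.
2. Enabling feature: C1 and C4 are ortho substituents (on C8a and C4a) of the hydroquinone ring, and C4–H is doubly benzylic and 1,5 to the carbonyl oxygen. In a 2-(naphthylmethyl)benzaldehyde, light therefore moves this hydrogen to oxygen and dearomatises the hydroquinone ring; re-aromatisation drives the cycloaddition.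
3. The aldehyde is cut at the CH(OH)–naphthyl bond into a 4-bromonaphthol ether and a 2-bromo-3,6-dialkoxybenzaldehyde; the benzene bromine is a placeholder for the formyl group.
4. Forward: naphthalene piece (2 steps), benzene piece (2 steps), union, deoxygenation and formylation; the cycloaddition then builds the saturated ring onto the hydroquinone ring, and oxidation plus one hydrogenolysis finish.
5. Helpers: three benzyl ethers, a benzyl ester on the dienophile (lost as CO2) and the C1 carbinol (oxidised to the ketone).
6. Stereochemistry: the only stereocentre, C4 (S), is set in the cycloaddition by a chiral titanium TADDOLate; C1 and C2 of the adduct are transient.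

Key step: step 8

Remark: 5-methoxynaphthalen-1-ol, 2-bromobenzene-1,4-diol and benzyl acrylate are taken as commercial.
Remark: the ligand enantiomer that leaves open the diene face leading to (4S) is chosen by trial.

**Step 1**
Reactants: 1 5-methoxynaphthalen-1-ol
Product: 2 4-bromo-5-methoxynaphthalen-1-ol
Conditions: NBS (1.0 equiv), MeCN, −20 to 0 °C, dark
Reagents that add atoms: N-bromosuccinimide, O=C1CCC(=O)N1Br
Why: Electrophilic aromatic bromination in which the free naphthol OH, the strongest donor, directs to its para position C4, while low temperature and one equivalent of reagent limit ortho and double bromination.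

**Step 2**
Reactants: 2 4-bromo-5-methoxynaphthalen-1-ol
Product: 3 4-(benzyloxy)-1-bromo-8-methoxynaphthalene
Conditions: BnBr, K2CO3, DMF, rt
Reagents that add atoms: benzyl bromide, BrCc1ccccc1
Why: Williamson ether synthesis of the naphtholate, which masks the acidic OH before the organolithium chemistry.

**Step 3**
Reactants: 4 2-bromobenzene-1,4-diol
Product: 5 1,4-bis(benzyloxy)-2-bromobenzene
Conditions: BnBr (2.2 equiv), K2CO3, DMF, 50 °C, under N2
Reagents that add atoms: benzyl bromide, BrCc1ccccc1
Why: Double Williamson ether synthesis, run under nitrogen so that the hydroquinone is not oxidised before it is alkylated.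

**Step 4**
Reactants: 5 1,4-bis(benzyloxy)-2-bromobenzene
Product: 7 3,6-bis(benzyloxy)-2-bromobenzaldehyde, via aryllithium 6 (not isolated)
Conditions: LiN(iPr)2, THF, −78 °C; DMF, −78 to 0 °C; H2O
Reagents that add atoms: N,N-dimethylformamide, CN(C)C=O
Why: Directed ortho-metalation at the one ring hydrogen flanked by bromine and benzyloxy (acidified by both), giving a 2-bromoaryllithium that is stable at −78 °C and is formylated by DMF.

**Step 5**
Reactants: 3 4-(benzyloxy)-1-bromo-8-methoxynaphthalene; 7 3,6-bis(benzyloxy)-2-bromobenzaldehyde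
Product: 9 [3,6-bis(benzyloxy)-2-bromophenyl][4-(benzyloxy)-8-methoxynaphthalen-1-yl]methanol (racemic), via naphthyllithium 8 (not isolated)
Conditions: 3, n-BuLi, THF, −78 °C; then 7, −78 to −40 °C; H2O
Reagents that add atoms: none
Why: Bromine–lithium exchange followed by 1,2-addition of the aryllithium to the aldehyde, which should outrun exchange with the aryl bromide of 7; the carbinol stereocentre is irrelevant because it is removed in step 6.

**Step 6**
Reactants: 9 [3,6-bis(benzyloxy)-2-bromophenyl][4-(benzyloxy)-8-methoxynaphthalen-1-yl]methanol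
Product: 10 4-(benzyloxy)-1-{[3,6-bis(benzyloxy)-2-bromophenyl]methyl}-8-methoxynaphthalene
Conditions: Et3SiH (3 equiv), CF3CO2H (5 equiv), CH2Cl2, −20 to 0 °C
Reagents that add atoms: none
Why: Ionic hydrogenation, in which the diarylmethyl cation (stabilised by the para-benzyloxy naphthalene ring) is captured by hydride from the silane before benzyl ethers or the aryl bromide are affected.

**Step 7**
Reactants: 10 4-(benzyloxy)-1-{[3,6-bis(benzyloxy)-2-bromophenyl]methyl}-8-methoxynaphthalene
Product: 12 3,6-bis(benzyloxy)-2-{[4-(benzyloxy)-8-methoxynaphthalen-1-yl]methyl}benzaldehyde, via aryllithium 11 (not isolated)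
Conditions: n-BuLi, THF, −78 °C, 10 min; DMF, −78 to 0 °C; H2O
Reagents that add atoms: N,N-dimethylformamide, CN(C)C=O
Why: Bromine–lithium exchange at −78 °C is faster than deprotonation of the diarylmethane CH2, and formylation of the aryllithium with DMF puts the aldehyde ortho to that CH2.

**Step 8**
Reactants: 12 3,6-bis(benzyloxy)-2-{[4-(benzyloxy)-8-methoxynaphthalen-1-yl]methyl}benzaldehyde; 13 benzyl acrylate (benzyl prop-2-enoate)
Product: 15 benzyl (1S,2S,4S)-5,8-bis(benzyloxy)-4-[4-(benzyloxy)-8-methoxynaphthalen-1-yl]-1-hydroxy-1,2,3,4-tetrahydronaphthalene-2-carboxylate, via photoenol 14 (not isolated)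
Conditions: Ti(OiPr)4 (2 equiv) and trans-2,2-dimethyl-α,α,α′,α′-tetraphenyl-1,3-dioxolane-4,5-dimethanol (TADDOL, 2.2 equiv, whichever enantiomer gives the drawn configuration of 15) premixed in toluene; 13 (3 equiv), degassed toluene, hν 366 nm (LED), rt
Reagents that add atoms: none
Why: Excitation of the alkoxybenzaldehyde chromophore at 366 nm (naphthalene and benzyl ethers do not absorb there), intersystem crossing and 1,5-hydrogen transfer from the doubly benzylic CH2 to the carbonyl oxygen give a 1,4-biradical that relaxes to the hydroxy-o-quinodimethane 14 with hydroxy and naphthyl groups outward. This is a photoenolization/Diels–Alder reaction, closest to the trapping of photoenols of 2-benzylbenzaldehydes by acrylates and fumarates and to the Ti(OiPr)4/TADDOL-mediated enantioselective variant with 2-alkylbenzaldehydes and unsaturated carbonyl dienophiles. The dienol oxygen is held on the chiral titanium TADDOLate, which also binds the acrylate carbonyl, so an intermolecular suprafacial [4π+2π] cycloaddition through an endo, titanium-templated transition state closes the new six-membered carbocycle while the benzene ring regains aromaticity; both C–C bonds (acrylate CH2 to the diarylmethine carbon, ester-bearing CH to the carbinol carbon) form in this one event. C4 is set by the diene face that the TADDOLate leaves open (ligand control), whereas C1 and C2 follow from the outward geometry of 14 and the endo rule (all-cis) and are erased in steps 9 and 10. The step needs regioselectivity (ester next to the carbinol carbon, secured by the titanium tether and by the larger HOMO coefficient at the naphthyl-bearing terminus, which bonds to the unsubstituted acrylate carbon), outward dienol geometry (secured by the bulk of the peri-methoxynaphthyl group) and enantiofacial selectivity (secured by the ligand).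

**Step 9**
Reactants: 15 benzyl (1S,2S,4S)-5,8-bis(benzyloxy)-4-[4-(benzyloxy)-8-methoxynaphthalen-1-yl]-1-hydroxy-1,2,3,4-tetrahydronaphthalene-2-carboxylate
Product: 16 benzyl (4S)-5,8-bis(benzyloxy)-4-[4-(benzyloxy)-8-methoxynaphthalen-1-yl]-1-oxo-1,2,3,4-tetrahydronaphthalene-2-carboxylate (C2 epimers and enol)
Conditions: Dess–Martin periodinane, CH2Cl2, 0 °C to rt
Reagents that add atoms: none
Why: Dess–Martin oxidation of the secondary benzylic alcohol under near-neutral conditions, which avoids retro-aldol cleavage and leaves the non-enolisable C4 centre untouched.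

**Step 10**
Reactants: 16 benzyl (4S)-5,8-bis(benzyloxy)-4-[4-(benzyloxy)-8-methoxynaphthalen-1-yl]-1-oxo-1,2,3,4-tetrahydronaphthalene-2-carboxylate
Product: 18 (4S)-5,8-dihydroxy-4-(4-hydroxy-8-methoxynaphthalen-1-yl)-3,4-dihydronaphthalen-1(2H)-one, via keto acid 17 (not isolated)
Conditions: H2 (1 atm), Pd on carbon (10% Pd), EtOAc/MeOH, rt, air excluded; then 40 °C
Reagents that add atoms: none
Why: Hydrogenolysis of the three aryl benzyl ethers and the benzyl ester, after which the β-keto acid decarboxylates through its cyclic six-membered transition state; the methyl ether and the C4 centre are not touched.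

**Compound list**

1 | 5-methoxynaphthalen-1-ol | COc1cccc2c(O)cccc12 | starting material
2 | 4-bromo-5-methoxynaphthalen-1-ol | COc1cccc2c(O)ccc(Br)c12 | intermediate
3 | 4-(benzyloxy)-1-bromo-8-methoxynaphthalene | COc1cccc2c(OCc3ccccc3)ccc(Br)c12 | intermediate
4 | 2-bromobenzene-1,4-diol | Oc1ccc(O)c(Br)c1 | starting material
5 | 1,4-bis(benzyloxy)-2-bromobenzene | Brc1cc(OCc2ccccc2)ccc1OCc1ccccc1 | intermediate
6 | [3,6-bis(benzyloxy)-2-bromophenyl]lithium | [Li]c1c(Br)c(OCc2ccccc2)ccc1OCc1ccccc1 | intermediate
7 | 3,6-bis(benzyloxy)-2-bromobenzaldehyde | O=Cc1c(Br)c(OCc2ccccc2)ccc1OCc1ccccc1 | intermediate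
8 | [4-(benzyloxy)-8-methoxynaphthalen-1-yl]lithium | [Li]c1ccc(OCc2ccccc2)c2cccc(OC)c12 | intermediate
9 | [3,6-bis(benzyloxy)-2-bromophenyl][4-(benzyloxy)-8-methoxynaphthalen-1-yl]methanol (racemic) | COc1cccc2c(OCc3ccccc3)ccc(C(O)c3c(Br)c(OCc4ccccc4)ccc3OCc3ccccc3)c12 | intermediate
10 | 4-(benzyloxy)-1-{[3,6-bis(benzyloxy)-2-bromophenyl]methyl}-8-methoxynaphthalene | COc1cccc2c(OCc3ccccc3)ccc(Cc3c(Br)c(OCc4ccccc4)ccc3OCc3ccccc3)c12 | intermediate
11 | (3,6-bis(benzyloxy)-2-{[4-(benzyloxy)-8-methoxynaphthalen-1-yl]methyl}phenyl)lithium | COc1cccc2c(OCc3ccccc3)ccc(Cc3c([Li])c(OCc4ccccc4)ccc3OCc3ccccc3)c12 | intermediate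
12 | 3,6-bis(benzyloxy)-2-{[4-(benzyloxy)-8-methoxynaphthalen-1-yl]methyl}benzaldehyde | COc1cccc2c(OCc3ccccc3)ccc(Cc3c(C=O)c(OCc4ccccc4)ccc3OCc3ccccc3)c12 | intermediate
13 | benzyl acrylate | C=CC(=O)OCc1ccccc1 | starting material
14 | photoenol: 1,4-bis(benzyloxy)-5-{[4-(benzyloxy)-8-methoxynaphthalen-1-yl]methylidene}-6-(hydroxymethylidene)cyclohexa-1,3-diene, hydroxy and naphthyl groups both outward | O/C=C1\C(OCc2ccccc2)=CC=C(OCc2ccccc2)/C1=C\c1ccc(OCc2ccccc2)c2cccc(OC)c12 | intermediate
15 | benzyl (1S,2S,4S)-5,8-bis(benzyloxy)-4-[4-(benzyloxy)-8-methoxynaphthalen-1-yl]-1-hydroxy-1,2,3,4-tetrahydronaphthalene-2-carboxylate | COc1cccc2c(OCc5ccccc5)ccc([C@@H]3C[C@H](C(=O)OCc5ccccc5)[C@H](O)c4c(OCc5ccccc5)ccc(OCc5ccccc5)c43)c12 | intermediate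
16 | benzyl (4S)-5,8-bis(benzyloxy)-4-[4-(benzyloxy)-8-methoxynaphthalen-1-yl]-1-oxo-1,2,3,4-tetrahydronaphthalene-2-carboxylate | COc1cccc2c(OCc5ccccc5)ccc([C@@H]3CC(C(=O)OCc5ccccc5)C(=O)c4c(OCc5ccccc5)ccc(OCc5ccccc5)c43)c12 | intermediate
17 | (4S)-5,8-dihydroxy-4-(4-hydroxy-8-methoxynaphthalen-1-yl)-1-oxo-1,2,3,4-tetrahydronaphthalene-2-carboxylic acid | COc1cccc2c(O)ccc([C@@H]3CC(C(=O)O)C(=O)c4c(O)ccc(O)c43)c12 | intermediate
18 | (4S)-5,8-dihydroxy-4-(4-hydroxy-8-methoxynaphthalen-1-yl)-3,4-dihydronaphthalen-1(2H)-one | COc1cccc2c(O)ccc([C@@H]3CCC(=O)c4c(O)ccc(O)c43)c12 | target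

**Totals and risks**

Total step count: 10. Longest linear sequence: 8 steps (steps 1, 2, 5–10 from 1; equally steps 3–10 from 4).

Steps most likely to fail:

1. Step 8. The excited aldehyde may lose its energy by intramolecular triplet transfer to the naphthalene, so that photoenolization is inefficient. The enantiofacial discrimination may also be insufficient, and ester exchange at titanium may erode the benzyl ester. Fallback, setting out from 10 and returning at 16: an anionic annulation with resolution. Bromine–lithium exchange of 10 (n-BuLi, THF, −78 °C, via 11) and quenching with CO2 should give 3,6-bis(benzyloxy)-2-{[4-(benzyloxy)-8-methoxynaphthalen-1-yl]methyl}benzoic acid F1. Benzylation (BnBr, K2CO3, DMF) should give benzyl 3,6-bis(benzyloxy)-2-{[4-(benzyloxy)-8-methoxynaphthalen-1-yl]methyl}benzoate F2. Deprotonation of its doubly benzylic CH2 with LiN(iPr)2 (THF, −78 °C) and addition of 13 should bring about Michael addition and Dieckmann closure to racemic benzyl 5,8-bis(benzyloxy)-4-[4-(benzyloxy)-8-methoxynaphthalen-1-yl]-1-oxo-1,2,3,4-tetrahydronaphthalene-2-carboxylate F3. Preparative chromatography on a chiral stationary phase should then provide 16.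

2. Step 1. Bromination may occur at the ortho position C2, or twice, instead of cleanly at the para position. Fallback, setting out from 1 and returning at 9: regiocontrol by symmetry and electronic differentiation. Methylation (MeI, K2CO3, acetone) should give symmetrical 1,5-dimethoxynaphthalene F4. Vilsmeier–Haack formylation (POCl3, DMF) can then give only 4,8-dimethoxynaphthalene-1-carbaldehyde F5. Nucleophilic demethylation with NaSEt in DMF should remove the methyl group para to the formyl group, the only one whose naphtholate is conjugated with the aldehyde, to give 4-hydroxy-8-methoxynaphthalene-1-carbaldehyde F6. Benzylation (BnBr, K2CO3, DMF) should give 4-(benzyloxy)-8-methoxynaphthalene-1-carbaldehyde F7. Aryllithium 6, made from 5 as in step 4, is then added to F7 instead of DMF and should give 9 directly.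

3. Step 10. The aryl ketone may be over-reduced, or the hindered benzyl ethers may be cleaved incompletely under hydrogenolysis. Fallback, setting out from 16 and returning at 18: Lewis-acid debenzylation. BCl3 with pentamethylbenzene as benzyl-cation acceptor (CH2Cl2, −78 °C) should cleave the three benzyl ethers and the benzyl ester while the unchelated naphthyl methyl ether survives. Aqueous work-up and warming to 40 °C should decarboxylate keto acid 17 to 18.

**Further compounds**

F1 | step 8 | 3,6-bis(benzyloxy)-2-{[4-(benzyloxy)-8-methoxynaphthalen-1-yl]methyl}benzoic acid | COc1cccc2c(OCc3ccccc3)ccc(Cc3c(C(=O)O)c(OCc4ccccc4)ccc3OCc3ccccc3)c12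
F2 | step 8 | benzyl 3,6-bis(benzyloxy)-2-{[4-(benzyloxy)-8-methoxynaphthalen-1-yl]methyl}benzoate | COc1cccc2c(OCc3ccccc3)ccc(Cc3c(C(=O)OCc4ccccc4)c(OCc4ccccc4)ccc3OCc3ccccc3)c12
F3 | step 8 | racemic benzyl 5,8-bis(benzyloxy)-4-[4-(benzyloxy)-8-methoxynaphthalen-1-yl]-1-oxo-1,2,3,4-tetrahydronaphthalene-2-carboxylate | COc1cccc2c(OCc5ccccc5)ccc(C3CC(C(=O)OCc5ccccc5)C(=O)c4c(OCc5ccccc5)ccc(OCc5ccccc5)c43)c12
F4 | step 1 | 1,5-dimethoxynaphthalene | COc1cccc2c(OC)cccc12
F5 | step 1 | 4,8-dimethoxynaphthalene-1-carbaldehyde | COc1cccc2c(OC)ccc(C=O)c12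
F6 | step 1 | 4-hydroxy-8-methoxynaphthalene-1-carbaldehyde | COc1cccc2c(O)ccc(C=O)c12
F7 | step 1 | 4-(benzyloxy)-8-methoxynaphthalene-1-carbaldehyde | COc1cccc2c(OCc3ccccc3)ccc(C=O)c12
F0 | step 10 | none | none
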